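The runs were computed for an exercise; the scatter is artificial.

The winter run held twice the reagent of the spring flask and ended with twice its target, so I looked for one number that would carry that proportion.

| setting | spring | winter | flask |
|---|---|---|---|
| starting material | 0.10 M | 0.10 M | 0.10 M |
| reagent | 0.18 M | 0.36 M | 0.180 M |
| capture agent | 0.10 M | 0.10 M | 0.100 M |
| free catalyst | 1.6 mM | 1.6 mM | 1.6 mM |
| temperature | −20 °C | −25 °C | −20 °C |
| remark | the very flask that is asked about, followed so far | run made earlier |  |
| time |  |  | 4.0 d |

| run | time / h | target / % | starting material / % |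
|---|---|---|---|
| spring | 5.00 | 17.9 | 62.8 |
| spring | 15.0 | 18.9 | 62.5 |
| spring | 25.0 | 17.5 | 62.3 |
| spring | 40.0 | 18.7 | 63.2 |
| spring | 60.0 | 18.5 | 62.7 |
| spring | 72.0 | 18.8 | 62.8 |
| winter | 0.250 | 11.5 | 77.0 |
| winter | 0.667 | 22.2 | 56.2 |
| winter | 1.33 | 28.4 | 40.4 |
| winter | 2.00 | 32.5 | 32.9 |
| winter | 2.50 | 34.6 | 30.5 |
| winter | 4.00 | 36.7 | 28.2 |

(readings scatter by 0.5 percentage points)

- the volume of additions can be left aside
- the earlier runs were read with a standard deviation of 0.5 percentage points
- a reading or a percentage of target counts all its forms, free or not
- a reading of starting material is of its free form alone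

- Thursday's: at 4.0 d raise the temperature by 20 K, then wait 50 h
- Saturday's: at 4.0 d take out 90% of the by-product then present, then wait 50 h
- Wednesday's: at 4.0 d add reagent, 50.0% of the amount charged, then wait 50 h
- Monday's: change nothing and wait 50 h more
- Friday's: at 4.0 d add free catalyst, 50.0% of the amount charged, then wait 50 h

- target, in percent of the starting material first charged, at 4.0 d
- the remedy with the largest gain of target, or "none" below 2 percentage points (Thursday's / Saturday's / Wednesday's / Monday's / Friday's / none)
- target present, in percent of the starting material first charged, after Thursday's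
- target present, in percent of the starting material first charged, after Friday's

The spring flask lay flat from its first reading at a mean target of 18.4%, with starting material still reading 62.8%, so I took the stop as the loss of the catalyst and counted the turnover number, target made per catalyst charged:

N(spring) = 11.5, N(winter, last reading) = 22.9

In logarithms, with the temperature difference between the two runs left aside, the slope of N against reagent came out as a reading of

log10(N ratio) / log10(reagent ratio) = 0.997

Each catalyst thus seemed to choose between reagent and loss at every round. Assuming that the capture agent does the taking, which neither run tests, I folded the givens into the survival number Φ, the turnovers per unit of [reagent]/[capture agent]: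

Φ = N [capture agent]/[reagent] = 6.38

I therefore expected the spring flask to stand at 18.4% at 4.0 d, with waiting, reagent, heat or removal offering nothing. Friday's catalyst, meeting the reagent and capture agent left, should turn over 10.5 times, giving 26.8%.

The forecast gave 18.4%, Friday's, 18.4% after Thursday's and, lower than my figure, 24.3% after Friday's, judging “So the catalyst is dead.”

The simulation gave 18.3%, Friday's, 18.3% after Thursday's and 26.9% after Friday's.

    reagent + catalyst intermediate B → catalyst intermediate C (k = 140 L mol⁻¹ min⁻¹, Ea = 49.0 kJ mol⁻¹)
    starting material + free catalyst ⇌ catalyst intermediate A (K = 7.40 L mol⁻¹, k = 560 L mol⁻¹ min⁻¹, Ea = 48.0 kJ mol⁻¹, ΔH = −57.0 kJ mol⁻¹)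
    catalyst intermediate D → free catalyst + target (k = 15.0 min⁻¹, Ea = 63.0 kJ mol⁻¹)
    catalyst intermediate C ⇌ by-product + catalyst intermediate D (K = 8.40 M, k = 9.10 min⁻¹, Ea = 72.0 kJ mol⁻¹, ΔH = 4.00 kJ mol⁻¹)
    catalyst intermediate A → catalyst intermediate B (k = 2.60 min⁻¹, Ea = 71.0 kJ mol⁻¹)
    reagent + free catalyst + target → free catalyst + over-reaction product (k = 12.0 L² mol⁻² min⁻¹, Ea = 49.0 kJ mol⁻¹)
    starting material + target ⇌ idle adduct, settled at all times (K = 270 L mol⁻¹, ΔH = −59.0 kJ mol⁻¹)
    capture agent + catalyst intermediate B → trapped intermediate (k = 21.0 L mol⁻¹ min⁻¹, Ea = 53.0 kJ mol⁻¹)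
    (constants at −20 °C)

At 96.0 h the spring flask held free catalyst at 0% and trapped intermediate at 100% of the catalyst charged. Part of the reason for what Friday's brings is the capture path: the same run without it shows −1.8 percentage points for Friday's, where with it the figure is 8.5 points. The simulated gain amounts to 10.7 turnovers per added catalyst, and Φ with the reagent and capture agent left gives 10.5.

In the neighbour flask with capture agent at 0.040 M, Φ with the charged amounts gives 46.0%, and the simulation gives 42.6%, with reagent down to 76% of its charge.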